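## Retrosynthetic overview

1. Target 11 ⇒ 10 (fluoride removal of two aryl silyl ethers) ⇒ 9 (O‑methylation of the C4 tertiary alcohol).
2. 9 ⇒ 5 + 6: the cyclopentenone is cut at C4–C5 (addition of the acyl anion equivalent of methoxyacetaldehyde to an aryl ketone) and at C6=C7 (aldol condensation).
3. This reveals a hidden mirror plane: 5 is an achiral 2,2‑diaroyloxirane, and choosing one of its two enantiotopic ketones and one face sets C3 and C4 in a single event.
4. 5 ⇒ 3 (chlorination, then Darzens closure with formaldehyde) ⇒ 1 (commercial bis‑anisyl diketone, methyl exchanged for TIPS).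
5. Ring order: oxirane first, on the symmetric diketone where no regio‑ or stereochemical question exists; cyclopentenone second.

Locants used below (1‑oxaspiro[2.4]heptane): O1, C2 = epoxide CH2, C3 = spiro carbon, C4 = C(OMe)Ar, C5 = C=O, C6 = C–OMe, C7 = C–Ar. The target is (3R,4R): the epoxide oxygen is trans to the C4 methoxy group and cis to the C4 aryl group.

Assumption: both antipodes of the triazolium precatalyst are available; the route is written for the one giving the (3R,4R) series, and its sense is confirmed on 9 (X‑ray or ECD) in the first run, which settles the choice.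

## Route

Step 1
Reactants: 1 1,3-bis(4-methoxyphenyl)propane-1,3-dione
Product: 2 1,3-bis(4-hydroxyphenyl)propane-1,3-dione
Conditions: BBr3 (5 equiv), CH2Cl2, −78 °C to rt; H2O work-up
Reagents that add atoms: none
Why: BBr3 cleavage of aryl methyl ethers; the 1,3-diketone is only held as a boron chelate that is released on aqueous work-up, and no stereocentre is involved.

Step 2
Reactants: 2 1,3-bis(4-hydroxyphenyl)propane-1,3-dione
Product: 3 1,3-bis[4-(triisopropylsilyloxy)phenyl]propane-1,3-dione
Conditions: TIPSCl (2.4 equiv), imidazole (5 equiv), DMF, rt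
Reagents that add atoms: triisopropylsilyl chloride, CC(C)[Si](Cl)(C(C)C)C(C)C
Why: Imidazole-promoted silylation of the two acidic phenols; TIPS is chosen because it survives carbonate, amine bases, the carbene catalyst and Ag2O but falls to fluoride at the end.

Step 3
Reactants: 3 1,3-bis[4-(triisopropylsilyloxy)phenyl]propane-1,3-dione
Product: 5 oxirane-2,2-diylbis{[4-(triisopropylsilyloxy)phenyl]methanone}, via 2-chloro-1,3-diketone 4 (not isolated)
Conditions: NCS (1.05 equiv), MeCN, rt; then (CH2O)n (3 equiv), K2CO3 (2 equiv), rt to 40 °C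
Reagents that add atoms: paraformaldehyde (reacts as formaldehyde), C=O
Why: Enol chlorination at C2 followed by a Darzens condensation, in which the chloro-diketone enolate adds to formaldehyde and the alkoxide displaces chloride (3-exo-tet); 5 is achiral, its two aroyl groups being enantiotopic.

Step 4
Reactants: 5 oxirane-2,2-diylbis{[4-(triisopropylsilyloxy)phenyl]methanone}; 6 methoxyacetaldehyde
Product: 9 (3R,4R)-4-hydroxy-6-methoxy-4,7-bis[4-(triisopropylsilyloxy)phenyl]-1-oxaspiro[2.4]hept-6-en-5-one, via benzoin adduct 7 (not isolated), via aldol adduct 8 (not isolated)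
Conditions: 6 (1.5 equiv, slow addition), cis-2-(pentafluorophenyl)-5a,10b-dihydro-4H,6H-indeno[2,1-b][1,2,4]triazolo[4,3-d][1,4]oxazin-2-ium tetrafluoroborate (15 mol %, in the antipode that leads to the 3R,4R series), iPr2NEt (1 equiv), LiCl (1 equiv), 4 Å MS, THF, 0 °C to rt; then DBU (1.5 equiv), 40 °C
Reagents that add atoms: none
Why: Proposed new method: the carbene turns 6 into a Breslow intermediate (acyl anion equivalent) that adds to one ketone of the lithium-chelated diketone 5 — a crossed aldehyde–ketone benzoin, known intermolecularly for activated ketones such as α-ketoesters and intramolecularly for enantiotopic-group-selective closure onto 1,3-diketones — where the chelate exposes the carbonyl face carrying the small epoxide oxygen (placing C4–OH cis to the epoxide CH2, the like relationship) and the chiral catalyst decides which of the two enantiotopic carbonyls is attacked, so C3 and C4 are set together; the reversible adduct 7 has a single enolisable position and is drained by LiCl/DBU aldol condensation onto the remaining aryl ketone, closing the cyclopentenone irreversibly.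

Step 5
Reactants: 9 (3R,4R)-4-hydroxy-6-methoxy-4,7-bis[4-(triisopropylsilyloxy)phenyl]-1-oxaspiro[2.4]hept-6-en-5-one
Product: 10 (3R,4R)-4,6-dimethoxy-4,7-bis[4-(triisopropylsilyloxy)phenyl]-1-oxaspiro[2.4]hept-6-en-5-one
Conditions: MeI (30 equiv), Ag2O (5 equiv), CaSO4, MeCN, 40 °C, dark
Reagents that add atoms: iodomethane, CI
Why: Purdie methylation of the acidic tertiary α-ketol without forming a free alkoxide, which avoids Payne rearrangement of the trans-disposed C4–O/epoxide pair and retro-benzoin; C3 and C4 are untouched.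

Step 6
Reactants: 10 (3R,4R)-4,6-dimethoxy-4,7-bis[4-(triisopropylsilyloxy)phenyl]-1-oxaspiro[2.4]hept-6-en-5-one
Product: 11 (3R,4R)-4,7-bis(4-hydroxyphenyl)-4,6-dimethoxy-1-oxaspiro[2.4]hept-6-en-5-one
Conditions: Bu4NF (2.5 equiv), AcOH (2.5 equiv), THF, 0 °C
Reagents that add atoms: none
Why: Fluoride cleavage of the two aryl silyl ethers, buffered with AcOH so that neither phenoxide chemistry nor base-induced opening of the vinyl epoxide intervenes; the stereocentres are untouched.

## Compound list

1 | 1,3-bis(4-methoxyphenyl)propane-1,3-dione | COc1ccc(cc1)C(=O)CC(=O)c1ccc(OC)cc1 | starting material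
2 | 1,3-bis(4-hydroxyphenyl)propane-1,3-dione | Oc1ccc(cc1)C(=O)CC(=O)c1ccc(O)cc1 | intermediate
3 | 1,3-bis[4-(triisopropylsilyloxy)phenyl]propane-1,3-dione | O=C(CC(=O)c1ccc(O[Si](C(C)C)(C(C)C)C(C)C)cc1)c1ccc(O[Si](C(C)C)(C(C)C)C(C)C)cc1 | intermediate
4 | 2-chloro-1,3-bis[4-(triisopropylsilyloxy)phenyl]propane-1,3-dione (formed in the flask, not isolated) | O=C(C(Cl)C(=O)c1ccc(O[Si](C(C)C)(C(C)C)C(C)C)cc1)c1ccc(O[Si](C(C)C)(C(C)C)C(C)C)cc1 | intermediate
5 | oxirane-2,2-diylbis{[4-(triisopropylsilyloxy)phenyl]methanone} (achiral; the two aroyl groups are enantiotopic) | O=C(c1ccc(O[Si](C(C)C)(C(C)C)C(C)C)cc1)C1(CO1)C(=O)c1ccc(O[Si](C(C)C)(C(C)C)C(C)C)cc1 | intermediate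
6 | methoxyacetaldehyde | COCC=O | starting material
7 | [(2R)-2-[(1R)-1-hydroxy-3-methoxy-2-oxo-1-[4-(triisopropylsilyloxy)phenyl]propyl]oxiran-2-yl][4-(triisopropylsilyloxy)phenyl]methanone (benzoin adduct, not isolated) | COCC(=O)[C@@](O)(c1ccc(O[Si](C(C)C)(C(C)C)C(C)C)cc1)[C@]1(CO1)C(=O)c1ccc(O[Si](C(C)C)(C(C)C)C(C)C)cc1 | intermediate
8 | (3S,4R)-4,7-dihydroxy-6-methoxy-4,7-bis[4-(triisopropylsilyloxy)phenyl]-1-oxaspiro[2.4]heptan-5-one (aldol adduct, not isolated; C6/C7 epimer mixture; same C3/C4 arrangement in space as 9, the C3 descriptor changes only because C7 is sp3) | COC1C(O)(c2ccc(O[Si](C(C)C)(C(C)C)C(C)C)cc2)[C@@]2(CO2)[C@](O)(c2ccc(O[Si](C(C)C)(C(C)C)C(C)C)cc2)C1=O | intermediate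
9 | (3R,4R)-4-hydroxy-6-methoxy-4,7-bis[4-(triisopropylsilyloxy)phenyl]-1-oxaspiro[2.4]hept-6-en-5-one (4-OH cis to the epoxide CH2) | COC1=C(c2ccc(O[Si](C(C)C)(C(C)C)C(C)C)cc2)[C@@]2(CO2)[C@](O)(c2ccc(O[Si](C(C)C)(C(C)C)C(C)C)cc2)C1=O | intermediate
10 | (3R,4R)-4,6-dimethoxy-4,7-bis[4-(triisopropylsilyloxy)phenyl]-1-oxaspiro[2.4]hept-6-en-5-one | COC1=C(c2ccc(O[Si](C(C)C)(C(C)C)C(C)C)cc2)[C@@]2(CO2)[C@](OC)(c2ccc(O[Si](C(C)C)(C(C)C)C(C)C)cc2)C1=O | intermediate
11 | (3R,4R)-4,7-bis(4-hydroxyphenyl)-4,6-dimethoxy-1-oxaspiro[2.4]hept-6-en-5-one (epoxide O trans to 4-OMe) | COC1=C(c2ccc(O)cc2)[C@@]2(CO2)[C@](OC)(c2ccc(O)cc2)C1=O | target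

## Step count and risks

Total steps: 6. Longest linear sequence: 6 (1 to 11; 6 enters at step 4).

**Step 4 (most likely to fail).** An intermolecular benzoin onto a hindered aryl ketone has no direct precedent. The carbene may be alkylated at the epoxide CH2. The like/unlike outcome rests on chelate control, which a polar Felkin–Anh preference would oppose.

Fallback, setting out from 5 and returning at 7: methoxyacetaldehyde 6 is converted with propane-1,3-dithiol and BF3·OEt2 (CH2Cl2, 0 °C) into 2-(methoxymethyl)-1,3-dithiane F1. This is deprotonated (n-BuLi, THF, −30 °C) to 2-lithio-2-(methoxymethyl)-1,3-dithiane F2, a stoichiometric acyl anion equivalent, which is added to 5 (1.0 equiv, THF, −78 °C, cold quench). Lithium chelation between ketone and epoxide oxygens steers attack to the face remote from the second aroyl group. After chromatographic removal of any unlike isomer this gives the racemic like dithiane carbinol F3, which is resolved by preparative chiral SFC to the (R,R)-dithiane carbinol F4. Dithiane removal (MeI, CaCO3, MeCN/H2O, 40 °C) gives 7, which is cyclised with LiCl/DBU exactly as in the second stage of step 4.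

**Step 5.** The C4 hydroxyl sits between an aryl group, a ketone and the spiro carbon and may not react. Under more forcing basic conditions the alkoxide is anti to the C3–O bond and can undergo Payne rearrangement.

Fallback, setting out from 7 and returning at 10: step 4 is stopped before DBU is added and 7 is isolated. It is methylated on the open-chain carbinol with MeOTf and 2,6-di-tert-butyl-4-methylpyridine (CH2Cl2, 0 °C to rt) to give the open-chain methyl ether F5, which can no longer undergo retro-benzoin or Payne chemistry. F5 is then closed with LiCl/DBU (THF, 40 °C) through the aldol adduct F6 (not isolated) to give 10 directly.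

**Step 3.** The hydroxymethyl adduct of 4 may revert, or the diketone may be deacylated, before the alkoxide displaces chloride at the fully substituted carbon.

Fallback, setting out from 3 and returning at 5: 3 is oxidised at C2 with Dess–Martin periodinane and pyridine (CH2Cl2, rt) to the vicinal triketone 1,3-bis[4-(triisopropylsilyloxy)phenyl]propane-1,2,3-trione F7. Its central, most electrophilic carbonyl takes up CH2N2 (Et2O, 0 °C) with loss of nitrogen to give 5.

## Further compounds

F1 | step 4 | 2-(methoxymethyl)-1,3-dithiane | COCC1SCCCS1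
F2 | step 4 | 2-lithio-2-(methoxymethyl)-1,3-dithiane | [Li]C1(COC)SCCCS1
F3 | step 4 | racemic like dithiane carbinol, (R,R) and (S,S) forms of [2-[hydroxy[2-(methoxymethyl)-1,3-dithian-2-yl][4-(triisopropylsilyloxy)phenyl]methyl]oxiran-2-yl][4-(triisopropylsilyloxy)phenyl]methanone | COCC1(SCCCS1)[C@@](O)(c1ccc(O[Si](C(C)C)(C(C)C)C(C)C)cc1)[C@]1(CO1)C(=O)c1ccc(O[Si](C(C)C)(C(C)C)C(C)C)cc1.COCC1(SCCCS1)[C@](O)(c1ccc(O[Si](C(C)C)(C(C)C)C(C)C)cc1)[C@@]1(CO1)C(=O)c1ccc(O[Si](C(C)C)(C(C)C)C(C)C)cc1
F4 | step 4 | [(2R)-2-[(R)-hydroxy[2-(methoxymethyl)-1,3-dithian-2-yl][4-(triisopropylsilyloxy)phenyl]methyl]oxiran-2-yl][4-(triisopropylsilyloxy)phenyl]methanone | COCC1(SCCCS1)[C@@](O)(c1ccc(O[Si](C(C)C)(C(C)C)C(C)C)cc1)[C@]1(CO1)C(=O)c1ccc(O[Si](C(C)C)(C(C)C)C(C)C)cc1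
F5 | step 5 | [(2R)-2-[(1R)-1,3-dimethoxy-2-oxo-1-[4-(triisopropylsilyloxy)phenyl]propyl]oxiran-2-yl][4-(triisopropylsilyloxy)phenyl]methanone | COCC(=O)[C@@](OC)(c1ccc(O[Si](C(C)C)(C(C)C)C(C)C)cc1)[C@]1(CO1)C(=O)c1ccc(O[Si](C(C)C)(C(C)C)C(C)C)cc1
F6 | step 5 | (3S,4R)-7-hydroxy-4,6-dimethoxy-4,7-bis[4-(triisopropylsilyloxy)phenyl]-1-oxaspiro[2.4]heptan-5-one (C6/C7 epimer mixture, not isolated) | COC1C(O)(c2ccc(O[Si](C(C)C)(C(C)C)C(C)C)cc2)[C@@]2(CO2)[C@](OC)(c2ccc(O[Si](C(C)C)(C(C)C)C(C)C)cc2)C1=O
F7 | step 3 | 1,3-bis[4-(triisopropylsilyloxy)phenyl]propane-1,2,3-trione | O=C(C(=O)C(=O)c1ccc(O[Si](C(C)C)(C(C)C)C(C)C)cc1)c1ccc(O[Si](C(C)C)(C(C)C)C(C)C)cc1
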